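Ring B is taken apart at two bonds, C1–aryl and C2–C3. The feature exploited is that C1, the diaryl methine, is bonded to C2, which carries the carboxyl-level carbon C9 and is bonded to C3 with its one-carbon arm C9': this is an aryl ynoate (C1≡C2–C9) on ring A whose ortho chain ends in a (Z)-allylic phosphate at C3. One nickel-catalysed operation adds the guaiacyl group from a boronic acid to C1 and lets the alkenylnickel at C2 displace the phosphate in an SN2' sense, closing ring B and setting C3 under ligand control. The resulting C1=C2 enoate and C3 vinyl group then deliver C1, C2 and both hydroxymethyl groups.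

Key step: step 9

Assumption: (S)-tBu-PHOX, (S)-4-tert-butyl-2-[2-(diphenylphosphanyl)phenyl]-4,5-dihydro-1,3-oxazole, paired with the Z-phosphate is taken to give the (3R)-vinyl centre; if the sense of induction is the opposite, the (R)-ligand is used with the same substrate.

Remark on ring A: direct bromination of phenol 1 or of its benzyl ether is not expected to be regioselective. The bromine is therefore introduced on a bulky silyl ether (steps 1–3), which is then exchanged for benzyl.

Step 1
Reactants: 1 3-hydroxy-4,5-dimethoxybenzaldehyde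
Product: 2 3,4-dimethoxy-5-[(triisopropylsilyl)oxy]benzaldehyde
Conditions: TIPSCl, imidazole, DMF, rt
Reagents that add atoms: chlorotriisopropylsilane, CC(C)[Si](Cl)(C(C)C)C(C)C
Why: Imidazole-promoted O-silylation of a phenol installs a bulky, still electron-releasing group that shields the ring position between the formyl and silyloxy groups for the next step.

Step 2
Reactants: 2 3,4-dimethoxy-5-[(triisopropylsilyl)oxy]benzaldehyde
Product: 3 2-bromo-3,4-dimethoxy-5-[(triisopropylsilyl)oxy]benzaldehyde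
Conditions: NBS, MeCN, rt, dark
Reagents that add atoms: N-bromosuccinimide, O=C1CCC(=O)N1Br
Why: Electrophilic aromatic bromination should occur para to the silyloxy group, at the carbon flanked by the formyl and a methoxy group (future C4a), because the only other free position is blocked by the triisopropylsilyl group.

Step 3
Reactants: 3 2-bromo-3,4-dimethoxy-5-[(triisopropylsilyl)oxy]benzaldehyde
Product: 5 5-(benzyloxy)-2-bromo-3,4-dimethoxybenzaldehyde, via cesium 4-bromo-5-formyl-2,3-dimethoxyphenolate 4 (not isolated)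
Conditions: CsF, BnBr, DMF, rt
Reagents that add atoms: benzyl bromide, BrCc1ccccc1; cesium fluoride, [Cs+].[F-] (cesium stays only in 4)
Why: Fluoride-induced desilylation followed in the same flask by Williamson benzylation of the phenolate gives a phenol protecting group that tolerates the later carbonate, alkoxide, organolithium and nickel conditions.

Step 4
Reactants: 5 5-(benzyloxy)-2-bromo-3,4-dimethoxybenzaldehyde; 6 allyltributylstannane
Product: 7 2-allyl-5-(benzyloxy)-3,4-dimethoxybenzaldehyde
Conditions: Pd(PPh3)4 (5 mol%), toluene, 110 °C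
Reagents that add atoms: none
Why: Stille coupling, in which zerovalent palladium inserts into the aryl–bromine bond activated by the ortho formyl group and the stannane transfers the allyl group without touching the aldehyde.

Step 5
Reactants: 7 2-allyl-5-(benzyloxy)-3,4-dimethoxybenzaldehyde; 8 (Z)-but-2-ene-1,4-diol
Product: 9 5-(benzyloxy)-2-[(2Z)-4-hydroxybut-2-en-1-yl]-3,4-dimethoxybenzaldehyde
Conditions: Ru(=CH-C6H4-2-OiPr)(SIMes)(S2C6H2Cl2-3,6) (5 mol%), THF, 22 °C
Reagents that add atoms: none
Why: Stereoretentive (Z-selective) olefin cross-metathesis, in which the ruthenium dithiolate catalyst (SIMes = 1,3-dimesitylimidazolidin-2-ylidene) carries the cis geometry of the diol into the new allylic alcohol while the aldehyde and benzyl ether are spectators.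

Step 6
Reactants: 9 5-(benzyloxy)-2-[(2Z)-4-hydroxybut-2-en-1-yl]-3,4-dimethoxybenzaldehyde; 10 dimethyl (1-diazo-2-oxopropyl)phosphonate
Product: 11 (2Z)-4-[4-(benzyloxy)-6-ethynyl-2,3-dimethoxyphenyl]but-2-en-1-ol
Conditions: K2CO3, MeOH, 0 °C → rt
Reagents that add atoms: none
Why: Ohira–Bestmann homologation converts the aryl aldehyde into the terminal alkyne under mild carbonate conditions that tolerate the free allylic alcohol and leave the Z-alkene unchanged.

Step 7
Reactants: 11 (2Z)-4-[4-(benzyloxy)-6-ethynyl-2,3-dimethoxyphenyl]but-2-en-1-ol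
Product: 14 methyl 3-{5-(benzyloxy)-2-[(2Z)-4-hydroxybut-2-en-1-yl]-3,4-dimethoxyphenyl}prop-2-ynoate, via trimethylsilyl ether alkyne 12 (not isolated), via trimethylsilyl ether ynoate 13 (not isolated)
Conditions: TMSCl, Et3N, THF, 0 °C, filter under Ar; n-BuLi, −78 °C; ClCO2Me, −78 → −20 °C; aq. citric acid, rt
Reagents that add atoms: methyl chloroformate, COC(=O)Cl; chlorotrimethylsilane, C[Si](C)(C)Cl (stays only in 12 and 13)
Why: Transient O-silylation masks the alcohol, the lithium acetylide is acylated by the chloroformate (alkynyllithium methoxycarbonylation), and the labile silyl ether is hydrolysed by mild acid on work-up, so the ynoate never meets fluoride or alkoxide.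

Step 8
Reactants: 14 methyl 3-{5-(benzyloxy)-2-[(2Z)-4-hydroxybut-2-en-1-yl]-3,4-dimethoxyphenyl}prop-2-ynoate
Product: 15 methyl 3-{5-(benzyloxy)-2-[(2Z)-4-[(diethoxyphosphoryl)oxy]but-2-en-1-yl]-3,4-dimethoxyphenyl}prop-2-ynoate
Conditions: ClP(O)(OEt)2, pyridine, DMAP (cat.), CH2Cl2, 0 °C
Reagents that add atoms: diethyl chlorophosphate, CCOP(=O)(Cl)OCC
Why: O-phosphorylation of the primary allylic alcohol with a phosphoryl chloride under amine base installs the leaving group last, at low temperature, so that the aryl ynoate is not attacked.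

Step 9
Reactants: 15 methyl 3-{5-(benzyloxy)-2-[(2Z)-4-[(diethoxyphosphoryl)oxy]but-2-en-1-yl]-3,4-dimethoxyphenyl}prop-2-ynoate; 16 [4-(benzyloxy)-3-methoxyphenyl]boronic acid
Product: 17 methyl (3R)-7-(benzyloxy)-1-[4-(benzyloxy)-3-methoxyphenyl]-3-ethenyl-5,6-dimethoxy-3,4-dihydronaphthalene-2-carboxylate
Conditions: Ni(OAc)2·4H2O (10 mol%), (S)-tBu-PHOX (10 mol%), 16 (2 equiv), MeCN/1,4-dioxane, 80 °C
Reagents that add atoms: none
Why: Transmetalation of 16 to the divalent nickel–phosphinooxazoline complex gives an arylnickel species that adds syn across the ynoate, aryl to C1 and nickel to C2 next to the ester; the alkenylnickel then isomerises reversibly (through its nickel allenoate form) until nickel lies cis to ring A, and C2 attacks C3 of the allylic phosphate in SN2' fashion with loss of diethyl phosphate, returning divalent nickel without a redox change. The closest known reaction type is the nickel-catalysed anti-carbometallative (arylative) cyclisation of alkyne-tethered electrophiles, allylic phosphates included, with arylboronic acids. Ring B closes in a 6-exo-trig mode, C2 bonding to C3 while the remaining alkene carbon stays outside the new ring as the vinyl group. The only new stereocentre, C3, is set by the chiral phosphinooxazoline on nickel, which selects one face of the Z-alkene in the ring-closing allylic substitution. The step needs regioselective arylnickelation (secured by the ester, which polarises the alkyne and stabilises nickel at C2), reaction through the cyclisable alkenylnickel isomer (secured because only that isomer reaches the tethered electrophile while the other reverts) and SN2' instead of SN2 attack (secured by the six- versus eight-membered ring size and the cis alkene).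

Step 10
Reactants: 17 methyl (3R)-7-(benzyloxy)-1-[4-(benzyloxy)-3-methoxyphenyl]-3-ethenyl-5,6-dimethoxy-3,4-dihydronaphthalene-2-carboxylate
Product: 19 methyl (3S)-7-(benzyloxy)-1-[4-(benzyloxy)-3-methoxyphenyl]-3-(hydroxymethyl)-5,6-dimethoxy-3,4-dihydronaphthalene-2-carboxylate, via C3 aldehyde 18 (not isolated)
Conditions: O3, CH2Cl2/MeOH, −78 °C (Sudan Red 7B end point); NaBH4, −78 → 0 °C
Reagents that add atoms: ozone, [O-][O+]=O
Why: Ozonolysis with reductive work-up cleaves the monosubstituted vinyl group faster than the hindered conjugated C1=C2 bond, and immediate cold borohydride reduction converts the enolisable C3 aldehyde into the C9' alcohol before C3 can epimerise (the descriptor changes from R to S only through the priority change).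

Step 11
Reactants: 19 methyl (3S)-7-(benzyloxy)-1-[4-(benzyloxy)-3-methoxyphenyl]-3-(hydroxymethyl)-5,6-dimethoxy-3,4-dihydronaphthalene-2-carboxylate
Product: 20 methyl (3S)-7-(benzyloxy)-1-[4-(benzyloxy)-3-methoxyphenyl]-3-{[(tert-butyldimethylsilyl)oxy]methyl}-5,6-dimethoxy-3,4-dihydronaphthalene-2-carboxylate
Conditions: TBSCl, imidazole, CH2Cl2, 0 °C → rt
Reagents that add atoms: tert-butyldimethylsilyl chloride, CC(C)(C)[Si](C)(C)Cl
Why: Imidazole-promoted silylation of the primary alcohol prevents lactonisation onto the C2 ester, so that C2 can later be equilibrated in the open-chain ester.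

Step 12
Reactants: 20 methyl (3S)-7-(benzyloxy)-1-[4-(benzyloxy)-3-methoxyphenyl]-3-{[(tert-butyldimethylsilyl)oxy]methyl}-5,6-dimethoxy-3,4-dihydronaphthalene-2-carboxylate
Product: 21 methyl (1R,2R,3S)-3-{[(tert-butyldimethylsilyl)oxy]methyl}-7-hydroxy-1-(4-hydroxy-3-methoxyphenyl)-5,6-dimethoxy-1,2,3,4-tetrahydronaphthalene-2-carboxylate (1,2-cis, 2,3-cis)
Conditions: H2 (4 bar), 10% Pd/C, EtOAc, rt
Reagents that add atoms: none
Why: Heterogeneous catalytic hydrogenation should deliver both hydrogens syn to the face of C1=C2 opposite the C3 silyloxymethyl group, which allylic strain with the C2 ester holds pseudoaxial, setting C1 as R with the ester cis to it, while both benzyl ethers are hydrogenolysed in the same operation.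

Step 13
Reactants: 21 methyl (1R,2R,3S)-3-{[(tert-butyldimethylsilyl)oxy]methyl}-7-hydroxy-1-(4-hydroxy-3-methoxyphenyl)-5,6-dimethoxy-1,2,3,4-tetrahydronaphthalene-2-carboxylate
Product: 22 methyl (1R,2S,3S)-3-{[(tert-butyldimethylsilyl)oxy]methyl}-7-hydroxy-1-(4-hydroxy-3-methoxyphenyl)-5,6-dimethoxy-1,2,3,4-tetrahydronaphthalene-2-carboxylate (1,2-trans, 2,3-trans)
Conditions: NaOMe (excess), MeOH/THF, 50 °C, Ar
Reagents that add atoms: none
Why: Base-mediated epimerisation through the ester enolate places the C2 ester trans to both neighbours (all three substituents pseudoequatorial) under thermodynamic control, while C1 and C3 carry no acidic hydrogen and keep their configuration.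

Step 14
Reactants: 22 methyl (1R,2S,3S)-3-{[(tert-butyldimethylsilyl)oxy]methyl}-7-hydroxy-1-(4-hydroxy-3-methoxyphenyl)-5,6-dimethoxy-1,2,3,4-tetrahydronaphthalene-2-carboxylate
Product: 23 (1R,2S,3S)-3-{[(tert-butyldimethylsilyl)oxy]methyl}-2-(hydroxymethyl)-1-(4-hydroxy-3-methoxyphenyl)-5,6-dimethoxy-1,2,3,4-tetrahydronaphthalen-7-ol
Conditions: LiAlH4 (excess), THF, 0 °C → rt
Reagents that add atoms: none
Why: Hydride reduction of the methyl ester gives the C9 primary alcohol, the phenoxides and the silyl ether being inert and no stereocentre being involved.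

Step 15
Reactants: 23 (1R,2S,3S)-3-{[(tert-butyldimethylsilyl)oxy]methyl}-2-(hydroxymethyl)-1-(4-hydroxy-3-methoxyphenyl)-5,6-dimethoxy-1,2,3,4-tetrahydronaphthalen-7-ol
Product: 24 (1R,2S,3S)-2,3-bis(hydroxymethyl)-1-(4-hydroxy-3-methoxyphenyl)-5,6-dimethoxy-1,2,3,4-tetrahydronaphthalen-7-ol
Conditions: HCl (1.25 M in MeOH), 0 °C → rt
Reagents that add atoms: none
Why: Acid-catalysed methanolysis of the primary silyl ether releases the C9' alcohol under conditions that leave the phenols, the diol and all three stereocentres unchanged.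

Compound list
1 | 3-hydroxy-4,5-dimethoxybenzaldehyde | O=Cc1cc(O)c(OC)c(OC)c1 | starting material
2 | 3,4-dimethoxy-5-[(triisopropylsilyl)oxy]benzaldehyde | O=Cc1cc(O[Si](C(C)C)(C(C)C)C(C)C)c(OC)c(OC)c1 | intermediate
3 | 2-bromo-3,4-dimethoxy-5-[(triisopropylsilyl)oxy]benzaldehyde | O=Cc1cc(O[Si](C(C)C)(C(C)C)C(C)C)c(OC)c(OC)c1Br | intermediate
4 | cesium 4-bromo-5-formyl-2,3-dimethoxyphenolate | O=Cc1cc([O-])c(OC)c(OC)c1Br.[Cs+] | intermediate (not isolated)
5 | 5-(benzyloxy)-2-bromo-3,4-dimethoxybenzaldehyde | O=Cc1cc(OCc2ccccc2)c(OC)c(OC)c1Br | intermediate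
6 | allyltributylstannane | C=CC[Sn](CCCC)(CCCC)CCCC | starting material
7 | 2-allyl-5-(benzyloxy)-3,4-dimethoxybenzaldehyde | O=Cc1cc(OCc2ccccc2)c(OC)c(OC)c1CC=C | intermediate
8 | (Z)-but-2-ene-1,4-diol | OC/C=C\CO | starting material
9 | 5-(benzyloxy)-2-[(2Z)-4-hydroxybut-2-en-1-yl]-3,4-dimethoxybenzaldehyde | O=Cc1cc(OCc2ccccc2)c(OC)c(OC)c1C/C=C\CO | intermediate
10 | dimethyl (1-diazo-2-oxopropyl)phosphonate | CC(=O)C(=[N+]=[N-])P(=O)(OC)OC | starting material
11 | (2Z)-4-[4-(benzyloxy)-6-ethynyl-2,3-dimethoxyphenyl]but-2-en-1-ol | C#Cc1cc(OCc2ccccc2)c(OC)c(OC)c1C/C=C\CO | intermediate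
12 | {[(2Z)-4-[4-(benzyloxy)-6-ethynyl-2,3-dimethoxyphenyl]but-2-en-1-yl]oxy}trimethylsilane | C#Cc1cc(OCc2ccccc2)c(OC)c(OC)c1C/C=C\CO[Si](C)(C)C | intermediate (not isolated)
13 | methyl 3-{5-(benzyloxy)-3,4-dimethoxy-2-[(2Z)-4-[(trimethylsilyl)oxy]but-2-en-1-yl]phenyl}prop-2-ynoate | COC(=O)C#Cc1cc(OCc2ccccc2)c(OC)c(OC)c1C/C=C\CO[Si](C)(C)C | intermediate (not isolated)
14 | methyl 3-{5-(benzyloxy)-2-[(2Z)-4-hydroxybut-2-en-1-yl]-3,4-dimethoxyphenyl}prop-2-ynoate | COC(=O)C#Cc1cc(OCc2ccccc2)c(OC)c(OC)c1C/C=C\CO | intermediate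
15 | methyl 3-{5-(benzyloxy)-2-[(2Z)-4-[(diethoxyphosphoryl)oxy]but-2-en-1-yl]-3,4-dimethoxyphenyl}prop-2-ynoate | COC(=O)C#Cc1cc(OCc2ccccc2)c(OC)c(OC)c1C/C=C\COP(=O)(OCC)OCC | intermediate
16 | [4-(benzyloxy)-3-methoxyphenyl]boronic acid | COc1cc(B(O)O)ccc1OCc1ccccc1 | starting material
17 | methyl (3R)-7-(benzyloxy)-1-[4-(benzyloxy)-3-methoxyphenyl]-3-ethenyl-5,6-dimethoxy-3,4-dihydronaphthalene-2-carboxylate | COC(=O)C1=C(c2ccc(OCc3ccccc3)c(OC)c2)c2cc(OCc3ccccc3)c(OC)c(OC)c2C[C@@H]1C=C | intermediate
18 | methyl (3S)-7-(benzyloxy)-1-[4-(benzyloxy)-3-methoxyphenyl]-3-formyl-5,6-dimethoxy-3,4-dihydronaphthalene-2-carboxylate | COC(=O)C1=C(c2ccc(OCc3ccccc3)c(OC)c2)c2cc(OCc3ccccc3)c(OC)c(OC)c2C[C@@H]1C=O | intermediate (not isolated)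
19 | methyl (3S)-7-(benzyloxy)-1-[4-(benzyloxy)-3-methoxyphenyl]-3-(hydroxymethyl)-5,6-dimethoxy-3,4-dihydronaphthalene-2-carboxylate | COC(=O)C1=C(c2ccc(OCc3ccccc3)c(OC)c2)c2cc(OCc3ccccc3)c(OC)c(OC)c2C[C@@H]1CO | intermediate
20 | methyl (3S)-7-(benzyloxy)-1-[4-(benzyloxy)-3-methoxyphenyl]-3-{[(tert-butyldimethylsilyl)oxy]methyl}-5,6-dimethoxy-3,4-dihydronaphthalene-2-carboxylate | COC(=O)C1=C(c2ccc(OCc3ccccc3)c(OC)c2)c2cc(OCc3ccccc3)c(OC)c(OC)c2C[C@@H]1CO[Si](C)(C)C(C)(C)C | intermediate
21 | methyl (1R,2R,3S)-3-{[(tert-butyldimethylsilyl)oxy]methyl}-7-hydroxy-1-(4-hydroxy-3-methoxyphenyl)-5,6-dimethoxy-1,2,3,4-tetrahydronaphthalene-2-carboxylate | COc1cc([C@@H]2c3cc(O)c(OC)c(OC)c3C[C@H](CO[Si](C)(C)C(C)(C)C)[C@@H]2C(=O)OC)ccc1O | intermediate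
22 | methyl (1R,2S,3S)-3-{[(tert-butyldimethylsilyl)oxy]methyl}-7-hydroxy-1-(4-hydroxy-3-methoxyphenyl)-5,6-dimethoxy-1,2,3,4-tetrahydronaphthalene-2-carboxylate | COc1cc([C@@H]2c3cc(O)c(OC)c(OC)c3C[C@H](CO[Si](C)(C)C(C)(C)C)[C@H]2C(=O)OC)ccc1O | intermediate
23 | (1R,2S,3S)-3-{[(tert-butyldimethylsilyl)oxy]methyl}-2-(hydroxymethyl)-1-(4-hydroxy-3-methoxyphenyl)-5,6-dimethoxy-1,2,3,4-tetrahydronaphthalen-7-ol | COc1cc([C@@H]2c3cc(O)c(OC)c(OC)c3C[C@H](CO[Si](C)(C)C(C)(C)C)[C@H]2CO)ccc1O | intermediate
24 | (1R,2S,3S)-2,3-bis(hydroxymethyl)-1-(4-hydroxy-3-methoxyphenyl)-5,6-dimethoxy-1,2,3,4-tetrahydronaphthalen-7-ol (CNP0197710.1) | COc1cc([C@@H]2c3cc(O)c(OC)c(OC)c3C[C@H](CO)[C@H]2CO)ccc1O | target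

Total step count: 15. Longest linear sequence: 15 steps (1 to 24); compounds 6, 8, 10 and 16 are bought.

Steps most likely to fail

Step 9. Three processes could undermine it: protodeboronation of 16 outpacing transmetalation; protonation of the first-formed alkenylnickel before it isomerises, which leaves an acyclic hydroarylation product; and weak facial discrimination at C3. The fallback closes ring B by allylic alkylation and adds the aryl group afterwards. It sets out from 9. Acylation with methyl chloroformate and pyridine gives the allylic methyl carbonate F1. Roskamp homologation of the aldehyde (methyl diazoacetate, NbCl5 cat., CH2Cl2) gives the β-keto ester F2. Intramolecular asymmetric Tsuji–Trost alkylation (Pd2(dba)3·CHCl3, DACH-phenyl Trost ligand of the enantiomeric series that gives 3R, CH2Cl2) closes the ring to the 3-vinyl-1-tetralone-2-carboxylate F3. Triflation (NaH, PhNTf2, THF) gives the enol triflate F4, and Suzuki–Miyaura coupling with 16 (Pd(PPh3)4, K3PO4, dioxane/H2O) returns to the route at 17.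

Step 10. Ozone may over-oxidise the electron-rich rings or the C1=C2 bond, and the C3 aldehyde may enolise, with loss of C3 configuration or double-bond migration. The fallback sets out from 17. Osmium-catalysed dihydroxylation of the vinyl group (OsO4 cat., NMO, acetone/H2O) is selective for the monosubstituted alkene and gives the vicinal diol F5. Periodate cleavage (NaIO4, THF/pH 7 buffer, 0 °C) gives aldehyde 18, which is reduced at once with NaBH4 (MeOH, −40 °C) to come back at 19.

Step 12. The hindered tetrasubstituted C1=C2 bond may be saturated incompletely, or facial selectivity may erode on the catalyst surface. The fallback sets out from 20. Electron-transfer conjugate reduction with Mg in MeOH keeps the benzyl ethers. C1 is protonated on the face away from the pseudoaxial C3 side chain, and the Mg(OMe)2 formed equilibrates C2, giving the trans,trans dibenzyl ester F6. Hydrogenolysis of the benzyl ethers alone (H2, 1 bar, 10% Pd/C, EtOAc) comes back to the route at 22, so step 13 is not needed.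

Further compounds
F1 | step 9 | (2Z)-4-[4-(benzyloxy)-6-formyl-2,3-dimethoxyphenyl]but-2-en-1-yl methyl carbonate | O=Cc1cc(OCc2ccccc2)c(OC)c(OC)c1C/C=C\COC(=O)OC
F2 | step 9 | methyl 3-{5-(benzyloxy)-3,4-dimethoxy-2-[(2Z)-4-[(methoxycarbonyl)oxy]but-2-en-1-yl]phenyl}-3-oxopropanoate | COC(=O)CC(=O)c1cc(OCc2ccccc2)c(OC)c(OC)c1C/C=C\COC(=O)OC
F3 | step 9 | methyl (3R)-7-(benzyloxy)-3-ethenyl-5,6-dimethoxy-1-oxo-1,2,3,4-tetrahydronaphthalene-2-carboxylate (C2 epimers and enol form) | COC(=O)C1C(=O)c2cc(OCc3ccccc3)c(OC)c(OC)c2C[C@@H]1C=C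
F4 | step 9 | methyl (3R)-7-(benzyloxy)-3-ethenyl-5,6-dimethoxy-1-{[(trifluoromethyl)sulfonyl]oxy}-3,4-dihydronaphthalene-2-carboxylate | COC(=O)C1=C(OS(=O)(=O)C(F)(F)F)c2cc(OCc3ccccc3)c(OC)c(OC)c2C[C@@H]1C=C
F5 | step 10 | methyl (3S)-7-(benzyloxy)-1-[4-(benzyloxy)-3-methoxyphenyl]-3-(1,2-dihydroxyethyl)-5,6-dimethoxy-3,4-dihydronaphthalene-2-carboxylate (both carbinol epimers) | COC(=O)C1=C(c2ccc(OCc3ccccc3)c(OC)c2)c2cc(OCc3ccccc3)c(OC)c(OC)c2C[C@@H]1C(O)CO
F6 | step 12 | methyl (1R,2S,3S)-7-(benzyloxy)-1-[4-(benzyloxy)-3-methoxyphenyl]-3-{[(tert-butyldimethylsilyl)oxy]methyl}-5,6-dimethoxy-1,2,3,4-tetrahydronaphthalene-2-carboxylate | COc1cc([C@@H]2c3cc(OCc4ccccc4)c(OC)c(OC)c3C[C@H](CO[Si](C)(C)C(C)(C)C)[C@H]2C(=O)OC)ccc1OCc1ccccc1
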